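The 1,2-dioxolane is cut across C4–C3 and O1–C5. C3 with its O2–O1 unit is a peroxycarbenium ion, made from the racemic silylperoxy ketal of methyl acetoacetate. C4 and the fully substituted C5 are a 2-methyl-1-alkene that carries the (R)-methyl centre and a spectator vinyl group. One chiral-anion-controlled [3+2] annulation forms both bonds, closes the ring and sets both quaternary centres, while ionisation erases the ketal stereocentre so that both ketal enantiomers converge. The acid-sensitive, nucleophilic phenyldiene is added afterwards by cross-metathesis and Suzuki coupling, with ester hydrolysis in the same pot.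

Key step: step 7

Assumption: the IDPi antipode and its 3,3'-aryl groups used in step 7 are those that screening shows to deliver the (3S,5R) ring, and ester 10 is taken as a catalogue compound.

Step 1
Reactants: 1 (R)-4-benzyl-3-propionyloxazolidin-2-one; 2 3-bromo-2-methylprop-1-ene (methallyl bromide)
Product: 4 (R)-4-benzyl-3-[(2S)-2,4-dimethylpent-4-enoyl]oxazolidin-2-one, via sodium Z-enolate 3 (not isolated)
Conditions: NaN(SiMe3)2, THF, −78 °C; then 2, −78 → −40 °C
Reagents that add atoms: none
Why: Evans asymmetric alkylation, in which the chelated sodium Z-enolate 3 should be alkylated by the allylic bromide on the face away from the benzyl group, setting the (2S) methyl centre with high diastereoselectivity.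

Step 2
Reactants: 4 (R)-4-benzyl-3-[(2S)-2,4-dimethylpent-4-enoyl]oxazolidin-2-one
Product: 5 (2S)-2,4-dimethylpent-4-en-1-ol
Conditions: LiBH4, H2O (1 equiv), Et2O, 0 °C
Reagents that add atoms: none
Why: Reductive cleavage of the N-acyl oxazolidinone by LiBH4 should give the primary alcohol and free the auxiliary without touching the stereocentre or the alkene.

Step 3
Reactants: 5 (2S)-2,4-dimethylpent-4-en-1-ol
Product: 6 (2S)-2,4-dimethylpent-4-en-1-yl 4-methylbenzenesulfonate
Conditions: TsCl, Et3N, DMAP (cat.), CH2Cl2, 0 °C → rt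
Reagents that add atoms: 4-toluenesulfonyl chloride, Cc1ccc(cc1)S(Cl)(=O)=O
Why: Sulfonylation of a primary alcohol, in which no bond to the stereocentre is made or broken.

Step 4
Reactants: 6 (2S)-2,4-dimethylpent-4-en-1-yl 4-methylbenzenesulfonate; 7 7-bromohept-1-ene
Product: 9 (4R)-2,4-dimethyldodeca-1,11-diene, via hept-6-enylmagnesium bromide 8 (not isolated)
Conditions: 7, Mg, THF, rt; then 6, Li2CuCl4 (cat.), THF, −78 °C → rt
Reagents that add atoms: none
Why: Copper-catalysed cross-coupling of a primary tosylate with a primary alkyl Grignard reagent should displace the sulfonate at the CH2 carbon next to the stereocentre, which is untouched (its descriptor changes to R only through the priority rules), and both alkenes are inert.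

Step 5
Reactants: 10 methyl 3-methylbut-3-enoate
Product: 12 methyl 3-hydroperoxy-3-methoxybutanoate, via carbonyl oxide 11 (not isolated)
Conditions: O3, CH2Cl2/MeOH, −78 °C; N2 purge, warm to rt, no reductant
Reagents that add atoms: ozone, [O-][O+]=O; methanol, CO
Why: Ozonolysis in methanol, in which the primary ozonide of a 1,1-disubstituted alkene should fragment to formaldehyde and the more substituted carbonyl oxide 11, which methanol traps as the racemic hydroperoxy ketal.

Step 6
Reactants: 12 methyl 3-hydroperoxy-3-methoxybutanoate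
Product: 13 methyl 3-methoxy-3-[(triethylsilyl)peroxy]butanoate (racemic)
Conditions: Et3SiCl, Et3N, DMAP (cat.), CH2Cl2, 0 °C
Reagents that add atoms: chlorotriethylsilane, CC[Si](Cl)(CC)CC
Why: O-Silylation of the hydroperoxide, which is safe from base-induced peroxide fragmentation because the ketal carbon carries no hydrogen.

Step 7
Reactants: 9 (4R)-2,4-dimethyldodeca-1,11-diene; 13 methyl 3-methoxy-3-[(triethylsilyl)peroxy]butanoate (racemic, 1.5 equiv)
Product: 16 methyl 2-[(3S,5R)-3,5-dimethyl-5-[(2R)-2-methyldec-9-en-1-yl]-1,2-dioxolan-3-yl]acetate, via peroxycarbenium ion 14 (not isolated), via tertiary carbocation 15 (not isolated)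
Conditions: chiral imidodiphosphorimidate Brønsted acid (IDPi, BINOL-derived, N-triflyl; 5 mol %), CH2Cl2, −78 → −40 °C; Et3N quench
Reagents that add atoms: none
Why: Proposed new method: the silylated IDPi should remove methoxide from 13 as Et3SiOMe to give peroxycarbenium ion 14 paired with the chiral anion, the CH2 terminus (C4) of the 2-methyl-1-alkene of 9 then adds to C3, and the tertiary cation 15 at C5 is captured by the distal silylated peroxide oxygen O1, which hands Et3Si+ back to the anion and so turns the catalyst over. The closest known reactions are the SnCl4- or TiCl4-promoted [3+2] annulation of triethylsilylperoxy ketals with 1,1-disubstituted alkenes (the same two bonds, without absolute control) and silylium-IDPi catalysis of additions to aliphatic oxocarbenium ions. The dioxolane closes by a five-membered cation–oxygen recombination at C5; this is a polar stepwise annulation in which no π bond is opened on closure, so exo/endo labels do not apply. C3 (S) is set in the C–C bond formation by the confined chiral anion, which must tell the methyl side from the CH2CO2Me side of 14, and because ionisation erases the stereocentre of racemic 13 both of its enantiomers converge; C5 (R) is set in the closure, where the anion and the new C3 centre should place CH2CO2Me and the long chain trans on the ring. The step needs chemoselectivity for the 2-methyl-1-alkene over the vinyl group and Markovnikov regioselectivity, both secured by the tertiary versus secondary cation, and this need is why the phenyldiene is absent from 9. The (R)-methyl centre of 9 is a remote spectator and is not touched.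

Step 8
Reactants: 16 methyl 2-[(3S,5R)-3,5-dimethyl-5-[(2R)-2-methyldec-9-en-1-yl]-1,2-dioxolan-3-yl]acetate; 17 4,4,5,5-tetramethyl-2-vinyl-1,3,2-dioxaborolane (vinylboronic acid pinacol ester, 3 equiv)
Product: 18 methyl 2-[(3S,5R)-3,5-dimethyl-5-[(2R,9E)-2-methyl-10-(4,4,5,5-tetramethyl-1,3,2-dioxaborolan-2-yl)dec-9-en-1-yl]-1,2-dioxolan-3-yl]acetate
Conditions: second-generation Hoveyda–Grubbs catalyst RuCl2(H2IMes)(=CH-C6H4-2-OiPr) (5 mol %), CH2Cl2, 40 °C
Reagents that add atoms: none
Why: Olefin cross-metathesis of the only remaining alkene with the vinylboronate should give the (E)-alkenylboronate under thermodynamic control, and the phosphine-free ruthenium carbene should tolerate the fully substituted dialkyl peroxide and the ester.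

Step 9
Reactants: 18 methyl 2-[(3S,5R)-3,5-dimethyl-5-[(2R,9E)-2-methyl-10-(4,4,5,5-tetramethyl-1,3,2-dioxaborolan-2-yl)dec-9-en-1-yl]-1,2-dioxolan-3-yl]acetate; 19 (E)-(2-bromovinyl)benzene
Product: 21 2-[(3S,5R)-3,5-dimethyl-5-[(2R,9E,11E)-2-methyl-12-phenyldodeca-9,11-dien-1-yl]-1,2-dioxolan-3-yl]acetic acid, via methyl ester 20 (not isolated)
Conditions: PdCl2(dppf) (5 mol %), LiOH (aq, excess), THF/H2O, degassed, rt → 40 °C; then 1 M HCl to pH 3
Reagents that add atoms: lithium hydroxide, [Li+].[OH-]
Why: Suzuki–Miyaura coupling should proceed with retention at both alkenyl partners to give the (9E,11E)-diene ester 20, which the excess LiOH saponifies in the same pot; neither peroxide carbon carries a hydrogen, so base-induced peroxide cleavage by α-deprotonation is not open.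

Compound list
1 | (R)-4-benzyl-3-propionyloxazolidin-2-one | CCC(=O)N1[C@H](Cc2ccccc2)COC1=O | starting material
2 | 3-bromo-2-methylprop-1-ene (methallyl bromide) | C=C(C)CBr | starting material
3 | sodium (Z)-enolate of 1 | C/C=C(\[O-])N1[C@H](Cc2ccccc2)COC1=O.[Na+] | intermediate
4 | (R)-4-benzyl-3-[(2S)-2,4-dimethylpent-4-enoyl]oxazolidin-2-one | C[C@H](C(=O)N1[C@H](Cc2ccccc2)COC1=O)CC(C)=C | intermediate
5 | (2S)-2,4-dimethylpent-4-en-1-ol | C[C@H](CO)CC(C)=C | intermediate
6 | (2S)-2,4-dimethylpent-4-en-1-yl 4-methylbenzenesulfonate | C[C@H](COS(=O)(=O)c1ccc(C)cc1)CC(C)=C | intermediate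
7 | 7-bromohept-1-ene | C=CCCCCCBr | starting material
8 | hept-6-enylmagnesium bromide | C=CCCCCC[Mg]Br | intermediate
9 | (4R)-2,4-dimethyldodeca-1,11-diene | C[C@H](CCCCCCC=C)CC(C)=C | intermediate
10 | methyl 3-methylbut-3-enoate | C=C(C)CC(=O)OC | starting material
11 | carbonyl oxide of methyl acetoacetate (methyl 3-(oxidooxidaniumylidene)butanoate) | CC(CC(=O)OC)=[O+][O-] | intermediate
12 | methyl 3-hydroperoxy-3-methoxybutanoate (racemic) | COC(C)(OO)CC(=O)OC | intermediate
13 | methyl 3-methoxy-3-[(triethylsilyl)peroxy]butanoate (racemic) | COC(C)(OO[Si](CC)(CC)CC)CC(=O)OC | intermediate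
14 | peroxycarbenium ion (cation shown; counter-ion is the IDPi anion) | CC(CC(=O)OC)=[O+]O[Si](CC)(CC)CC | intermediate
15 | tertiary carbocation at C5, open-chain adduct with C3 already (S) | C[C@H](CCCCCCC=C)C[C+](C)C[C@@](C)(CC(=O)OC)OO[Si](CC)(CC)CC | intermediate
16 | methyl 2-[(3S,5R)-3,5-dimethyl-5-[(2R)-2-methyldec-9-en-1-yl]-1,2-dioxolan-3-yl]acetate | C[C@H](CCCCCCC=C)C[C@]1(C)C[C@@](C)(CC(=O)OC)OO1 | intermediate
17 | 4,4,5,5-tetramethyl-2-vinyl-1,3,2-dioxaborolane | C=CB1OC(C)(C)C(C)(C)O1 | starting material
18 | methyl 2-[(3S,5R)-3,5-dimethyl-5-[(2R,9E)-2-methyl-10-(4,4,5,5-tetramethyl-1,3,2-dioxaborolan-2-yl)dec-9-en-1-yl]-1,2-dioxolan-3-yl]acetate | C[C@H](CCCCCC/C=C/B1OC(C)(C)C(C)(C)O1)C[C@]2(C)C[C@@](C)(CC(=O)OC)OO2 | intermediate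
19 | (E)-(2-bromovinyl)benzene | Br/C=C/c1ccccc1 | starting material
20 | methyl 2-[(3S,5R)-3,5-dimethyl-5-[(2R,9E,11E)-2-methyl-12-phenyldodeca-9,11-dien-1-yl]-1,2-dioxolan-3-yl]acetate | C[C@H](CCCCCC/C=C/C=C/c1ccccc1)C[C@]1(C)C[C@@](C)(CC(=O)OC)OO1 | intermediate
21 | 2-[(3S,5R)-3,5-dimethyl-5-[(2R,9E,11E)-2-methyl-12-phenyldodeca-9,11-dien-1-yl]-1,2-dioxolan-3-yl]acetic acid (CNP0196394.4) | C[C@H](CCCCCC/C=C/C=C/c1ccccc1)C[C@]1(C)C[C@@](C)(CC(=O)O)OO1 | target

Total step count: 9
Longest linear sequence: 7 steps (steps 1, 2, 3, 4, 7, 8, 9)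

Steps most likely to fail

Step 7 (key annulation). The ion pair may discriminate poorly between the two faces of C3 or of the C5 cation. The strong acid may also trigger migration to oxygen within the silyl peroxide, or the tertiary cation may lose a proton before the ring closes. The fallback uses known chemistry, a covalent auxiliary with the stoichiometric SnCl4-promoted silylperoxy ketal/alkene annulation; it sets out from 9 and returns at 16. Its partner is built from 3-methylbut-3-enoic acid. Activation as the mixed pivalic anhydride (PivCl, Et3N) and acylation of lithiated (S)-4-benzyloxazolidin-2-one should give (S)-4-benzyl-3-(3-methylbut-3-enoyl)oxazolidin-2-one F1. Ozonolysis in CH2Cl2/MeOH at −78 °C should give (S)-4-benzyl-3-(3-hydroperoxy-3-methoxybutanoyl)oxazolidin-2-one F2, and Et3SiCl/Et3N should give (S)-4-benzyl-3-[3-methoxy-3-(triethylsilylperoxy)butanoyl]oxazolidin-2-one F3. Treatment of 9 and F3 with SnCl4 (1 equiv, CH2Cl2, −78 °C) should give the dioxolane imides. No facial induction is relied on: the oxazolidinone stereocentre close to C3 should make the ring diastereomers separable by chromatography or crystallisation. The isomer taken is (S)-4-benzyl-3-{2-[(3S,5R)-3,5-dimethyl-5-[(2R)-2-methyldec-9-en-1-yl]-1,2-dioxolan-3-yl]acetyl}oxazolidin-2-one F4. NaOMe in MeOH at 0 °C then returns 16 and the auxiliary.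

Step 9 (coupling and saponification). Zerovalent palladium or its phosphine may cleave the O–O bond, and hydroxide may open the ring by β-elimination from the ester enolate. The boronate may also protodeboronate. The fallback avoids palladium and strong base; it sets out from 16 and returns at 20 and then 21. Cross-metathesis of 16 with (E)-buta-1,3-dien-1-ylbenzene (second-generation Hoveyda–Grubbs catalyst RuCl2(H2IMes)(=CH-C6H4-2-OiPr), CH2Cl2, 40 °C) should give ester 20 directly. Here 20 is isolated, purified from geometric isomers, and hydrolysed to 21 with pig liver esterase at pH 7 (or Me3SnOH, 1,2-dichloroethane, 60 °C).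

Step 8 (cross-metathesis). E/Z control may be low, turnover may be slow, or 16 may homodimerise. The fallback is an olefination; it sets out from 16 and returns at 20. Lemieux–Johnson cleavage (OsO4 cat., NaIO4, 2,6-lutidine, dioxane/H2O) should give methyl 2-[(3S,5R)-3,5-dimethyl-5-[(2R)-2-methyl-9-oxononyl]-1,2-dioxolan-3-yl]acetate F5. Horner–Wadsworth–Emmons reaction with the preformed lithium anion of diethyl [(2E)-3-phenylprop-2-en-1-yl]phosphonate (LiN(SiMe3)2, THF, −78 → 0 °C) should give 20 with the new alkene E. Ester 20 is then saponified with LiOH as in the second half of step 9.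

Further compounds
F1 | step 7 | (S)-4-benzyl-3-(3-methylbut-3-enoyl)oxazolidin-2-one | C=C(C)CC(=O)N1[C@@H](Cc2ccccc2)COC1=O
F2 | step 7 | (S)-4-benzyl-3-(3-hydroperoxy-3-methoxybutanoyl)oxazolidin-2-one (both ketal epimers) | COC(C)(OO)CC(=O)N1[C@@H](Cc2ccccc2)COC1=O
F3 | step 7 | (S)-4-benzyl-3-[3-methoxy-3-(triethylsilylperoxy)butanoyl]oxazolidin-2-one (both ketal epimers) | COC(C)(OO[Si](CC)(CC)CC)CC(=O)N1[C@@H](Cc2ccccc2)COC1=O
F4 | step 7 | (S)-4-benzyl-3-{2-[(3S,5R)-3,5-dimethyl-5-[(2R)-2-methyldec-9-en-1-yl]-1,2-dioxolan-3-yl]acetyl}oxazolidin-2-one | C[C@H](CCCCCCC=C)C[C@]1(C)C[C@@](C)(CC(=O)N2[C@@H](Cc3ccccc3)COC2=O)OO1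
F5 | step 8 | methyl 2-[(3S,5R)-3,5-dimethyl-5-[(2R)-2-methyl-9-oxononyl]-1,2-dioxolan-3-yl]acetate | C[C@H](CCCCCCC=O)C[C@]1(C)C[C@@](C)(CC(=O)OC)OO1
F0 | step 9 | none | none
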